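What stays behind in the dawn flask is substrate, about 40.2% by the mean readings, and the products account for the partner.

common to all: catalyst 10 µM
- dawn: substrate 2 mM; partner 1.5 mM; run made earlier
- spring: substrate 2 mM; partner 3.3 mM; run made earlier
- flask: substrate 2.0 mM; partner 2.20 mM; time 1.0 h

- dawn (time / min: target / %, over-reaction product / %): 5.00: 46, 15; 8.00: 43, 17; 12.0: 47, 14; 20.0: 46, 15; 40.0: 45, 15; 60.0: 40, 16
- spring (time / min: target / %, over-reaction product / %): 10.0: 28, 70; 20.0: 25, 68; 30.0: 24, 69; 40.0: 27, 67; 50.0: 28, 71; 60.0: 26, 68

(each reading ± 1.5 percentage points)

- the numbers in the tables scatter with a standard deviation of 1.5 percentage points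
- the reaction counts as stopped when no species that holds the substrate changes by six tenths of a point or more over the second half of the time

- the state of affairs at 1.0 h: stopped, and by what, or still going (forward and back rates have come level / no working catalyst is left / it is still moving / the partner has run out first / all of the substrate has reacted)
- amount of target at 1.0 h, in percent of the substrate charged
- amount of over-reaction product at 1.0 h, in percent of the substrate charged

Let x and p be [substrate] and [target] as fractions of the substrate charge, and o the same for [over-reaction product]. Take one partner per target and two per over-reaction product. The mean dawn readings, 44.5% and 15.3%, then use 75.1% against 75.0% charged. Spring, with 26.3% and 68.8%, uses 164% against 165%. Both runs read flat from the first point, apart from the last dawn target of 40%.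

If both steps carry the same partner and catalyst factors, these cancel: dp/dx = κp/x − 1. Integration gives p = (x^κ − x)/(1 − κ). One pass of κ = ln(x + p(1 − κ))/ln x from 0.600 reads 0.598 from dawn and 0.618 from spring. Their mean, 0.608, is carried as κ, the selectivity factor, second rate constant over first.

For the flask, the balance p = 2(1 − x) − [partner]/[substrate] at charge, started from x = 22.5%, gives x = 22.2%. My reckoning is then target 45.5% and over-reaction product 32.3%, with partner as limiting reagent.

The forecast says the partner has run out first, with target 46% and over-reaction product 32%: “It should be finished well before 1 h.”

The flask's state is: the partner has run out first. It holds target 45.3% and over-reaction product 32.4%, with partner at 0% and substrate at 22%.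

    substrate + partner + catalyst → catalyst + target (k = 1.30 × 10⁶ M⁻² s⁻¹)
    partner + catalyst + target → catalyst + over-reaction product (k = 8.00 × 10⁵ M⁻² s⁻¹)

Moved alone, partner shifts the over-reaction product by 5 points at 2.01 mM and 2.37 mM. With κ, the flask's substrate of 22.4% corresponds to target 45.6%. The neighbour charged with 1.3 mM of partner ends with substrate at 46.9%, where κ gives target 41.3%, and that flask holds 41.2%.

(The runs were computed for an exercise.)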